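**Retrosynthetic overview**
1. Target 16 comes from methyl ether 14 by O‑demethylation; 14 comes from α‑acetoxy ketone 12 by reductive removal of the C2 oxygen (SmI2).
2. Key disconnection C2–C3: hydroxy ketone 11 is made from aryl glyoxal 5 and (2E,6E)‑farnesyl‑Bpin 9 by a chiral‑phosphoric‑acid‑catalysed carbonyl allylation. γ‑Attack creates the quaternary carbon with its vinyl group; the 2E geometry plus the catalyst fix (2S,3S), which is 3R in the target once C2 is deoxygenated.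
3. Glyoxal 5 comes from ketone 3 (Riley oxidation), and 3 from 2‑methoxy‑6‑methylbenzoic acid 1 and MeLi. Boronate 9 comes from farnesyl chloride 8, and 8 from (2E,6E)‑farnesol 6.
4. No ring is formed; the benzene ring is bought.

Assumption: (2E,6E)‑farnesol and 2‑methoxy‑6‑methylbenzoic acid are bought geometrically and isomerically pure, and the facial sense of (S)‑TRIP with the α‑keto aldehyde is taken by analogy with simple aldehydes (this exact substrate class is not precedented).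

**Route**

Step 1
Reactants: 1 2‑methoxy‑6‑methylbenzoic acid
Product: 3 1‑(2‑methoxy‑6‑methylphenyl)ethan‑1‑one, via dilithium gem‑diolate 2 (not isolated)
Conditions: MeLi (2.3 equiv), THF, 0 °C to rt; inverse quench into cold 1 M HCl
Reagents that add atoms: methyllithium [Li]C
Why: Organolithium addition to a lithium carboxylate (Gilman ketone synthesis) stops at the dilithium gem‑diolate, which collapses to the methyl ketone only on acidic work‑up, so no tertiary alcohol forms.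

Step 2
Reactants: 3 1‑(2‑methoxy‑6‑methylphenyl)ethan‑1‑one
Product: 5 2‑(2‑methoxy‑6‑methylphenyl)‑2‑oxoacetaldehyde, via glyoxal hydrate 4 (not isolated)
Conditions: SeO2 (1.2 equiv), 1,4‑dioxane/H2O (20:1), 100 °C; filter Se; toluene azeotrope, Kugelrohr distillation
Reagents that add atoms: selenium dioxide O=[Se]=O
Why: Riley oxidation of the acetyl CH3 through its enol gives the aryl glyoxal (2,6‑disubstituted aryl glyoxals such as mesitylglyoxal are made this way), and azeotropic drying returns the hydrate to the free aldehyde; aryl methyl ether and aryl CH3 are inert.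

Step 3
Reactants: 6 (2E,6E)‑farnesol
Product: 8 (2E,6E)‑farnesyl chloride, via alkoxysulfonium chloride 7 (not isolated)
Conditions: NCS (1.1 equiv), Me2S (1.2 equiv), CH2Cl2, −40 to 0 °C
Reagents that add atoms: N‑chlorosuccinimide O=C1CCC(=O)N1Cl
Why: Corey–Kim‑type chlorination: chloride displaces DMSO from the alkoxysulfonium salt by SN2 at the primary allylic carbon, without allylic transposition or loss of the 2E geometry.

Step 4
Reactants: 8 (2E,6E)‑farnesyl chloride
Product: 9 4,4,5,5‑tetramethyl‑2‑[(2E,6E)‑3,7,11‑trimethyldodeca‑2,6,10‑trien‑1‑yl]‑1,3,2‑dioxaborolane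
Conditions: B2pin2 (1.1 equiv), Pd2(dba)3 (1 mol%), THF, 60 °C
Reagents that add atoms: bis(pinacolato)diboron CC1(C)OB(OC1(C)C)B1OC(C)(C)C(C)(C)O1
Why: Pd‑catalysed Miyaura‑type allylic borylation through a π‑allyl‑palladium that is borylated at the unhindered terminus with retention of the 2E geometry; the pinacol ester is configurationally stable and can be chromatographed.

Step 5
Reactants: 5 2‑(2‑methoxy‑6‑methylphenyl)‑2‑oxoacetaldehyde; 9 (2E,6E)‑farnesyl‑Bpin
Product: 11 (2S,3S,6E)‑3‑ethenyl‑2‑hydroxy‑1‑(2‑methoxy‑6‑methylphenyl)‑3,7,11‑trimethyldodeca‑6,10‑dien‑1‑one, via pinacol borate ester 10 (not isolated)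
Conditions: (S)‑TRIP [(S)‑3,3′‑bis(2,4,6‑triisopropylphenyl)‑1,1′‑binaphthyl‑2,2′‑diyl hydrogen phosphate] (5 mol%), 4 Å MS, toluene, −30 to 0 °C; aq. NaHCO3 work‑up
Reagents that add atoms: none
Why: Chiral‑phosphoric‑acid‑catalysed carbonyl allylboration through a Zimmerman–Traxler chair: the 2E boronate puts the homogeranyl chain equatorial and the methyl axial, fixing C3 relative to C2 (OH anti to homogeranyl), while (S)‑TRIP directs γ‑attack to the Si face of the formyl group, setting C2 as S and the quaternary C3 as S (3R after C2 is deoxygenated); only the unhindered aldehyde of 5 reacts.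

Step 6
Reactants: 11 (2S,3S,6E)‑hydroxy ketone
Product: 12 (2S,3S,6E)‑3‑ethenyl‑1‑(2‑methoxy‑6‑methylphenyl)‑3,7,11‑trimethyl‑1‑oxododeca‑6,10‑dien‑2‑yl acetate
Conditions: Ac2O (3 equiv), pyridine, DMAP (0.2 equiv), CH2Cl2, 0 °C to rt
Reagents that add atoms: acetic anhydride CC(=O)OC(C)=O
Why: DMAP‑catalysed acetylation of the hindered secondary alcohol turns the C2 oxygen into a leaving group for the next step; no stereocentre is touched.

Step 7
Reactants: 12 (2S,3S,6E)‑α‑acetoxy ketone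
Product: 14 (3R,6E)‑3‑ethenyl‑1‑(2‑methoxy‑6‑methylphenyl)‑3,7,11‑trimethyldodeca‑6,10‑dien‑1‑one, via samarium(III) enolate 13 (not isolated)
Conditions: SmI2 (2.5 equiv, 0.1 M in THF), MeOH (10 equiv), THF, −78 °C, 20 min; aq. NH4Cl
Reagents that add atoms: none
Why: SmI2 reductive cleavage of an α‑acyloxy ketone: two‑electron reduction expels acetate to give the samarium enolate, which MeOH protonates; the C2 stereocentre is erased on purpose and the quaternary C3 is untouched (its descriptor changes from S to R only because the priorities change).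

Step 8
Reactants: 14 (3R,6E)‑methyl ether ketone
Product: 16 (3R,6E)‑3‑ethenyl‑1‑(2‑hydroxy‑6‑methylphenyl)‑3,7,11‑trimethyldodeca‑6,10‑dien‑1‑one, via sodium phenolate 15 (not isolated)
Conditions: EtSNa (4 equiv), DMF, 110 °C; then cold 1 M HCl
Reagents that add atoms: none
Why: Thiolate SN2 O‑demethylation of the ortho‑acyl anisole under non‑acidic conditions, which spare the acid‑sensitive triene; the quaternary centre cannot epimerise.

**Compound list**
1 | 2‑methoxy‑6‑methylbenzoic acid | COc1cccc(C)c1C(=O)O | starting material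
2 | dilithium 1‑(2‑methoxy‑6‑methylphenyl)ethane‑1,1‑diolate | COc1cccc(C)c1C(C)([O-])[O-].[Li+].[Li+] | intermediate
3 | 1‑(2‑methoxy‑6‑methylphenyl)ethan‑1‑one | COc1cccc(C)c1C(C)=O | intermediate
4 | 2,2‑dihydroxy‑1‑(2‑methoxy‑6‑methylphenyl)ethan‑1‑one (glyoxal hydrate) | COc1cccc(C)c1C(=O)C(O)O | intermediate
5 | 2‑(2‑methoxy‑6‑methylphenyl)‑2‑oxoacetaldehyde | COc1cccc(C)c1C(=O)C=O | intermediate
6 | (2E,6E)‑3,7,11‑trimethyldodeca‑2,6,10‑trien‑1‑ol ((2E,6E)‑farnesol) | OC/C=C(\C)CC/C=C(\C)CCC=C(C)C | starting material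
7 | dimethyl{[(2E,6E)‑3,7,11‑trimethyldodeca‑2,6,10‑trien‑1‑yl]oxy}sulfonium chloride | C[S+](C)OC/C=C(\C)CC/C=C(\C)CCC=C(C)C.[Cl-] | intermediate
8 | (2E,6E)‑1‑chloro‑3,7,11‑trimethyldodeca‑2,6,10‑triene ((2E,6E)‑farnesyl chloride) | ClC/C=C(\C)CC/C=C(\C)CCC=C(C)C | intermediate
9 | 4,4,5,5‑tetramethyl‑2‑[(2E,6E)‑3,7,11‑trimethyldodeca‑2,6,10‑trien‑1‑yl]‑1,3,2‑dioxaborolane ((2E,6E)‑farnesyl‑Bpin) | CC1(C)OB(C/C=C(\C)CC/C=C(\C)CCC=C(C)C)OC1(C)C | intermediate
10 | 2‑{[(2S,3S,6E)‑3‑ethenyl‑1‑(2‑methoxy‑6‑methylphenyl)‑3,7,11‑trimethyl‑1‑oxododeca‑6,10‑dien‑2‑yl]oxy}‑4,4,5,5‑tetramethyl‑1,3,2‑dioxaborolane | C=C[C@](C)(CC/C=C(\C)CCC=C(C)C)[C@H](OB1OC(C)(C)C(C)(C)O1)C(=O)c1c(C)cccc1OC | intermediate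
11 | (2S,3S,6E)‑3‑ethenyl‑2‑hydroxy‑1‑(2‑methoxy‑6‑methylphenyl)‑3,7,11‑trimethyldodeca‑6,10‑dien‑1‑one | C=C[C@](C)(CC/C=C(\C)CCC=C(C)C)[C@H](O)C(=O)c1c(C)cccc1OC | intermediate
12 | (2S,3S,6E)‑3‑ethenyl‑1‑(2‑methoxy‑6‑methylphenyl)‑3,7,11‑trimethyl‑1‑oxododeca‑6,10‑dien‑2‑yl acetate | C=C[C@](C)(CC/C=C(\C)CCC=C(C)C)[C@H](OC(C)=O)C(=O)c1c(C)cccc1OC | intermediate
13 | diiodosamarium(III) C1=C2 enolate of 14 (C3 configuration unchanged) | C=C[C@](C)(CC/C=C(\C)CCC=C(C)C)C=C(O[Sm](I)I)c1c(C)cccc1OC | intermediate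
14 | (3R,6E)‑3‑ethenyl‑1‑(2‑methoxy‑6‑methylphenyl)‑3,7,11‑trimethyldodeca‑6,10‑dien‑1‑one | C=C[C@](C)(CC/C=C(\C)CCC=C(C)C)CC(=O)c1c(C)cccc1OC | intermediate
15 | sodium 2‑[(3R,6E)‑3‑ethenyl‑3,7,11‑trimethyldodeca‑6,10‑dienoyl]‑3‑methylphenolate | C=C[C@](C)(CC/C=C(\C)CCC=C(C)C)CC(=O)c1c(C)cccc1[O-].[Na+] | intermediate
16 | (3R,6E)‑3‑ethenyl‑1‑(2‑hydroxy‑6‑methylphenyl)‑3,7,11‑trimethyldodeca‑6,10‑dien‑1‑one (CNP0202916.1) | C=C[C@](C)(CC/C=C(\C)CCC=C(C)C)CC(=O)c1c(C)cccc1O | target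

**Step count and risks**
Total steps: 8 (steps 1–2 arene branch, steps 3–4 terpene branch, steps 5–8 after union).
Longest linear sequence: 6 steps (6 → 8 → 9 → 11 → 12 → 14 → 16; the branch from 1 is equally long).

Most likely to fail:

1. Step 5. Asymmetric induction on an α‑keto aldehyde with a hindered γ,γ‑disubstituted boronate is the least precedented operation: the reaction may be slow, the uncatalysed background may erode ee, and the facial sense is assigned by analogy. The fallback replaces catalyst control by resolution; it sets out from 5 and 9 and returns at 14. Stir 5 with 9 in toluene at rt without catalyst: the chair transition state still gives only the anti pair, so borate 10 forms together with its mirror image, the (2R,3R)‑borate F1 (not isolated). Work‑up gives 11 mixed 1:1 with the (2R,3R)‑hydroxy ketone F2. Acylate the mixture with (1S)‑(−)‑camphanic chloride (pyridine, DMAP, CH2Cl2) to the diastereomeric esters, the (2S,3S)‑camphanate F3 and the (2R,3R)‑camphanate F4, and separate them by chromatography or crystallisation. Treat F3 with SmI2/MeOH in THF at −78 °C; the camphanate is expelled just as acetate is in step 7, giving 14 directly.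

2. Step 7. The twisted, hindered aryl ketone may be reduced sluggishly, or the ketyl may over‑reduce to the alcohol. The fallback is a radical‑chain deoxygenation; it sets out from 11 and returns at 14. Convert 11 with phenyl chlorothionoformate (pyridine, DMAP, CH2Cl2) into the O‑phenyl thionocarbonate F5, then heat with Bu3SnH and AIBN in toluene at 80 °C (Barton–McCombie). The α‑aroyl radical is stabilised, so it should be quenched by the stannane before it can add to the neighbouring vinyl group.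

3. Step 8. SN2 demethylation of a twisted, weakly activated anisole may need forcing temperatures on a late‑stage polyene. The fallback switches to chelation‑directed Lewis‑acid cleavage; it sets out from 14 and returns at 16. Treat 14 with BCl3 (1.5 equiv) in CH2Cl2 at −78 to −40 °C: boron binds the ketone and ether oxygens, chloride removes the methyl group, and the resulting aryloxydichloroborane chelate F6 (not isolated) is hydrolysed to 16 by a cold NaHCO3 quench. Low temperature and short contact time are needed to keep the Lewis acid away from the trisubstituted alkenes.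

**Further compounds**
F1 | step 5 | 2‑{[(2R,3R,6E)‑3‑ethenyl‑1‑(2‑methoxy‑6‑methylphenyl)‑3,7,11‑trimethyl‑1‑oxododeca‑6,10‑dien‑2‑yl]oxy}‑4,4,5,5‑tetramethyl‑1,3,2‑dioxaborolane (mirror image of 10) | C=C[C@@](C)(CC/C=C(\C)CCC=C(C)C)[C@@H](OB1OC(C)(C)C(C)(C)O1)C(=O)c1c(C)cccc1OC
F2 | step 5 | (2R,3R,6E)‑3‑ethenyl‑2‑hydroxy‑1‑(2‑methoxy‑6‑methylphenyl)‑3,7,11‑trimethyldodeca‑6,10‑dien‑1‑one (mirror image of 11) | C=C[C@@](C)(CC/C=C(\C)CCC=C(C)C)[C@@H](O)C(=O)c1c(C)cccc1OC
F3 | step 5 | (2S,3S,6E)‑3‑ethenyl‑1‑(2‑methoxy‑6‑methylphenyl)‑3,7,11‑trimethyl‑1‑oxododeca‑6,10‑dien‑2‑yl (1S,4R)‑4,7,7‑trimethyl‑3‑oxo‑2‑oxabicyclo[2.2.1]heptane‑1‑carboxylate | C=C[C@](C)(CC/C=C(\C)CCC=C(C)C)[C@H](OC(=O)[C@@]12CC[C@@](C)(C(=O)O1)C2(C)C)C(=O)c1c(C)cccc1OC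
F4 | step 5 | (2R,3R,6E)‑3‑ethenyl‑1‑(2‑methoxy‑6‑methylphenyl)‑3,7,11‑trimethyl‑1‑oxododeca‑6,10‑dien‑2‑yl (1S,4R)‑4,7,7‑trimethyl‑3‑oxo‑2‑oxabicyclo[2.2.1]heptane‑1‑carboxylate | C=C[C@@](C)(CC/C=C(\C)CCC=C(C)C)[C@@H](OC(=O)[C@@]12CC[C@@](C)(C(=O)O1)C2(C)C)C(=O)c1c(C)cccc1OC
F5 | step 7 | O‑[(2S,3S,6E)‑3‑ethenyl‑1‑(2‑methoxy‑6‑methylphenyl)‑3,7,11‑trimethyl‑1‑oxododeca‑6,10‑dien‑2‑yl] O‑phenyl carbonothioate | C=C[C@](C)(CC/C=C(\C)CCC=C(C)C)[C@H](OC(=S)Oc1ccccc1)C(=O)c1c(C)cccc1OC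
F6 | step 8 | dichloro{2‑[(3R,6E)‑3‑ethenyl‑3,7,11‑trimethyldodeca‑6,10‑dienoyl]‑3‑methylphenoxy}borane | C=C[C@](C)(CC/C=C(\C)CCC=C(C)C)CC(=O)c1c(C)cccc1OB(Cl)Cl
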